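**Strategy.** Everything rests on disconnecting the C3–C4 bond of the cyclohexanone ring (7-oxabicyclo[4.1.0]heptan-2-one numbering: C2 ketone, C3 acyloxy carbon, C4 side-chain carbon). The key step reads the C2 ketone/C3 oxygen pair as an α-keto aldehyde and the C3–O/C4–C(=CH2) unit as a carbonyl-ene retron. One copper-bis(oxazoline)-catalysed intramolecular glyoxal-ene reaction closes the six-membered carbocycle, sets C3 and C4 trans and creates the 1,1-disubstituted alkene. Its precursor is an acyclic epoxy keto aldehyde with a prenyl terminus, so the oxirane is already in place when the carbocycle closes. The isopropenyl group is then grown into the dienone, and a closing singlet-oxygen ene reaction installs the hydroperoxide.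

Key step: step 6

Remark: locants refer to the 7-oxabicyclo[4.1.0]heptan-2-one core (C1 methyl-bearing oxirane carbon, C2 ketone, C3 acyloxy carbon, C4 side-chain carbon, C5 methylene, C6 oxirane CH); side-chain carbons carry primes.
Assumption: boronate 18 is bought as such; keto aldehyde 12 is drawn as the free aldehyde although it is expected to be handled partly as its hydrate.

Step 1
Reactants: 1 prop-2-yn-1-ol; 2 methylmagnesium bromide; 3 1-bromo-3-methylbut-2-ene
Product: 5 (2Z)-2,6-dimethylhepta-2,5-dien-1-ol, via alkenylmagnesium chelate 4 (not isolated)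
Conditions: 2 (2.3 equiv), CuI (10 mol %), Et2O, −10 °C → rt; then 3, THF, 0 °C → rt; H2O quench
Reagents that add atoms: none
Why: Copper-catalysed anti-carbomagnesiation of the magnesium propargylic alkoxide puts the methyl group on the internal carbon and magnesium on the terminus, held cis to oxygen in chelate 4, and copper-mediated SN2 allylation of this alkenyl–metal bond with prenyl bromide proceeds with retention, which fixes the Z geometry (hydroxymethyl cis to the chain) that the cis-fused oxirane later requires.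

Step 2
Reactants: 5 (2Z)-2,6-dimethylhepta-2,5-dien-1-ol
Product: 6 [(2R,3S)-2-methyl-3-(3-methylbut-2-en-1-yl)oxiran-2-yl]methanol
Conditions: Ti(OiPr)4 (10 mol %), D-(−)-diethyl tartrate (12 mol %), t-BuOOH, 4 Å MS, CH2Cl2, −20 °C
Reagents that add atoms: tert-butyl hydroperoxide, CC(C)(C)OO
Why: Katsuki–Sharpless asymmetric epoxidation with the tetravalent-titanium tartrate complex epoxidises only the alkene of the allylic alcohol, stereospecifically (Z alkene to cis-oxirane), and D-(−)-tartrate is chosen because L-(+)-tartrate is known to give the (2S,3R) series with (Z)-2-methylalk-2-en-1-ols, so the (2R,3S) oxirane (future C1 and C6) should result.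

Step 3
Reactants: 6 [(2R,3S)-2-methyl-3-(3-methylbut-2-en-1-yl)oxiran-2-yl]methanol
Product: 7 (2S,3S)-2-methyl-3-(3-methylbut-2-en-1-yl)oxirane-2-carbaldehyde
Conditions: Dess–Martin periodinane, NaHCO3, CH2Cl2, 0 °C → rt
Reagents that add atoms: none
Why: Dess–Martin oxidation of the primary alcohol under bicarbonate buffering leaves the oxirane and the alkene alone, and the quaternary α-carbon rules out epimerisation.

Step 4
Reactants: 7 (2S,3S)-2-methyl-3-(3-methylbut-2-en-1-yl)oxirane-2-carbaldehyde; 8 1,3-dithiane
Product: 10 (1,3-dithian-2-yl)[(2R,3S)-2-methyl-3-(3-methylbut-2-en-1-yl)oxiran-2-yl]methanol (both carbinol epimers), via 2-lithio-1,3-dithiane 9 (not isolated)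
Conditions: 8, n-BuLi, THF, −30 °C; then 7, −78 °C; H2O quench
Reagents that add atoms: none
Why: Corey–Seebach addition of the lithiated dithiane (a formyl-anion equivalent that supplies the future C3) to the aldehyde is far faster than oxirane opening at −78 °C; the new carbinol centre forms without control and is erased in step 5.

Step 5
Reactants: 10 (1,3-dithian-2-yl)[(2R,3S)-2-methyl-3-(3-methylbut-2-en-1-yl)oxiran-2-yl]methanol
Product: 12 2-[(2S,3S)-2-methyl-3-(3-methylbut-2-en-1-yl)oxiran-2-yl]-2-oxoacetaldehyde, via acyl dithiane 11 (not isolated)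
Conditions: Dess–Martin periodinane (4 equiv), CH2Cl2/MeCN/H2O, 0 °C → rt; crude 12 kept cold, dried azeotropically with toluene and used at once
Reagents that add atoms: water, O
Why: Dess–Martin periodinane oxidises the carbinol to the 2-acyl-1,3-dithiane 11 and then, in the wet medium, removes the dithioacetal by hypervalent-iodine-mediated oxidative hydrolysis, two known roles of this reagent that spare alkenes and oxiranes.

Step 6
Reactants: 12 2-[(2S,3S)-2-methyl-3-(3-methylbut-2-en-1-yl)oxiran-2-yl]-2-oxoacetaldehyde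
Product: 13 (1S,3S,4S,6S)-3-hydroxy-1-methyl-4-(prop-1-en-2-yl)-7-oxabicyclo[4.1.0]heptan-2-one
Conditions: [Cu((S,S)-t-Bu-box)(H2O)2](SbF6)2 (10 mol %; t-Bu-box = 2,2′-(propane-2,2-diyl)bis[(4S)-4-tert-butyl-4,5-dihydro-1,3-oxazole]), 4 Å MS, CH2Cl2, −40 → 0 °C
Reagents that add atoms: none
Why: Divalent copper chelates the two carbonyl oxygens of the keto aldehyde, and the tethered trisubstituted alkene adds to the activated aldehyde carbon through a concerted but asynchronous six-membered ene transition state in which a methyl hydrogen passes to the aldehyde oxygen, so the C3–C4 bond, the C3 carbinol and the isopropenyl group arise together. The closest known reactions are the type 1 intramolecular carbonyl-ene cyclisation of citronellal to isopulegol and the bis(oxazoline)-copper-catalysed ene reactions of glyoxylates and of unsaturated α-keto esters. The carbocycle closes in a 6-exo-trig mode at the aldehyde carbon, through a half-chair because the oxirane keeps C2, C1, C6 and C5 coplanar. C3 is set by the catalyst, whose (S,S)-tert-butyl ligand should leave the Si face of the chelated aldehyde open as it does for glyoxylate, giving 3S; C4 is set by the closed transition state, in which the chelated C3–O bond (eclipsed with the ketone) and the alkene are both pseudo-equatorial and the hydrogen comes from the methyl group cis to the vinylic hydrogen, so that C3–O and the isopropenyl group end up trans (4S). The step needs the aldehyde and not the ketone to act as enophile (more electrophilic carbon, six- instead of five-membered closure), an intact oxirane (weak chelated Lewis acid, electron-poor α,β-epoxy ketone) and face selection relative to the oxirane stereocentres, which is placed under catalyst control because the intrinsic bias of the half-chair is expected to be small.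

Step 7
Reactants: 13 (1S,3S,4S,6S)-3-hydroxy-1-methyl-4-(prop-1-en-2-yl)-7-oxabicyclo[4.1.0]heptan-2-one; 14 (2E)-2-methylbut-2-enoyl chloride
Product: 15 (1S,3S,4S,6S)-1-methyl-2-oxo-4-(prop-1-en-2-yl)-7-oxabicyclo[4.1.0]heptan-3-yl (2E)-2-methylbut-2-enoate
Conditions: 14, pyridine, DMAP (cat.), CH2Cl2, 0 °C
Reagents that add atoms: none
Why: Nucleophile-catalysed (DMAP) acylation of the secondary α-ketol with the acid chloride forms no stereocentre, the tigloyl unit keeps its stable E geometry, and C3 stays in the trans (diequatorial) arrangement, which is also the thermodynamically preferred one should enolisation occur.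

Step 8
Reactants: 15 (1S,3S,4S,6S)-1-methyl-2-oxo-4-(prop-1-en-2-yl)-7-oxabicyclo[4.1.0]heptan-3-yl (2E)-2-methylbut-2-enoate
Product: 17 (1S,3S,4S,6S)-1-methyl-2-oxo-4-(3-oxoprop-1-en-2-yl)-7-oxabicyclo[4.1.0]heptan-3-yl (2E)-2-methylbut-2-enoate, via allylic alcohol 16 (not isolated)
Conditions: SeO2 (30 mol %), t-BuOOH (3 equiv), CH2Cl2, rt; aqueous wash; then activated MnO2, CH2Cl2, rt
Reagents that add atoms: selenium dioxide, O=[Se]=O; tert-butyl hydroperoxide, CC(C)(C)OO
Why: Riley allylic oxidation in its catalytic SeO2/t-BuOOH form (ene reaction, then [2,3]-sigmatropic shift) attacks the only electron-rich alkene and should take hydrogen from the methyl group in preference to the inductively deactivated ring methine, and MnO2 then oxidises only the allylic alcohol 16 to the enal.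

Step 9
Reactants: 17 (1S,3S,4S,6S)-1-methyl-2-oxo-4-(3-oxoprop-1-en-2-yl)-7-oxabicyclo[4.1.0]heptan-3-yl (2E)-2-methylbut-2-enoate; 18 4,4,5,5-tetramethyl-2-(2-methylbut-3-en-2-yl)-1,3,2-dioxaborolane
Product: 20 (1S,3S,4S,6S)-4-(3-hydroxy-6-methylhepta-1,5-dien-2-yl)-1-methyl-2-oxo-7-oxabicyclo[4.1.0]heptan-3-yl (2E)-2-methylbut-2-enoate (both C3′ epimers), via pinacol borate ester 19 (not isolated)
Conditions: 18 (1.5 equiv), toluene, 40 °C; then aq. NaHCO3, rt
Reagents that add atoms: none
Why: Allylboration through a closed six-membered Zimmerman–Traxler transition state is selective for the aldehyde over the ketone, the esters and the oxirane, and its inherent allylic transposition turns the tertiary boronate into the linear prenyl carbinol; the new carbinol centre forms without control and is erased in step 10.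

Step 10
Reactants: 20 (1S,3S,4S,6S)-4-(3-hydroxy-6-methylhepta-1,5-dien-2-yl)-1-methyl-2-oxo-7-oxabicyclo[4.1.0]heptan-3-yl (2E)-2-methylbut-2-enoate
Product: 21 (1S,3S,4S,6S)-1-methyl-4-(6-methyl-3-oxohepta-1,5-dien-2-yl)-2-oxo-7-oxabicyclo[4.1.0]heptan-3-yl (2E)-2-methylbut-2-enoate
Conditions: Dess–Martin periodinane, NaHCO3, CH2Cl2, 0 °C; used directly
Reagents that add atoms: none
Why: Buffered Dess–Martin oxidation converts the allylic carbinol into the ketone under neutral conditions that should not move the β,γ-double bond into conjugation.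

Step 11
Reactants: 21 (1S,3S,4S,6S)-1-methyl-4-(6-methyl-3-oxohepta-1,5-dien-2-yl)-2-oxo-7-oxabicyclo[4.1.0]heptan-3-yl (2E)-2-methylbut-2-enoate
Product: 22 (1S,3S,4S,6S)-4-[(4E)-6-hydroperoxy-6-methyl-3-oxohepta-1,4-dien-2-yl]-1-methyl-2-oxo-7-oxabicyclo[4.1.0]heptan-3-yl (2E)-2-methylbut-2-enoate
Conditions: O2, tetraphenylporphyrin (1 mol %), visible light, CH2Cl2, −20 °C; chromatography without reductive work-up
Reagents that add atoms: dioxygen, O=O
Why: In this Schenck ene reaction singlet oxygen attacks the only electron-rich (trisubstituted) alkene, abstraction of a hydrogen from the methylene flanked by the ketone and the alkene is expected to be favoured because it creates the conjugated enone, the oxygen ends up on the tertiary carbon, and the new double bond forms E because the acyl substituent sits pseudo-equatorial in the ene transition state.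

**Compound list**

1 | prop-2-yn-1-ol | C#CCO | starting material
2 | methylmagnesium bromide | C[Mg]Br | starting material
3 | 1-bromo-3-methylbut-2-ene (prenyl bromide) | CC(C)=CCBr | starting material
4 | bromomagnesium (2Z)-3-(bromomagnesio)-2-methylprop-2-en-1-olate (alkenylmagnesium chelate) | Br[Mg]/C=C(/C)CO[Mg]Br | intermediate
5 | (2Z)-2,6-dimethylhepta-2,5-dien-1-ol | CC(C)=CC/C=C(/C)CO | intermediate
6 | [(2R,3S)-2-methyl-3-(3-methylbut-2-en-1-yl)oxiran-2-yl]methanol | CC(C)=CC[C@@H]1O[C@]1(C)CO | intermediate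
7 | (2S,3S)-2-methyl-3-(3-methylbut-2-en-1-yl)oxirane-2-carbaldehyde | CC(C)=CC[C@@H]1O[C@]1(C)C=O | intermediate
8 | 1,3-dithiane | C1CSCSC1 | starting material
9 | 2-lithio-1,3-dithiane | [Li]C1SCCCS1 | intermediate
10 | (1,3-dithian-2-yl)[(2R,3S)-2-methyl-3-(3-methylbut-2-en-1-yl)oxiran-2-yl]methanol (both carbinol epimers) | CC(C)=CC[C@@H]1O[C@]1(C)C(O)C1SCCCS1 | intermediate
11 | (1,3-dithian-2-yl)[(2S,3S)-2-methyl-3-(3-methylbut-2-en-1-yl)oxiran-2-yl]methanone | CC(C)=CC[C@@H]1O[C@]1(C)C(=O)C1SCCCS1 | intermediate
12 | 2-[(2S,3S)-2-methyl-3-(3-methylbut-2-en-1-yl)oxiran-2-yl]-2-oxoacetaldehyde | CC(C)=CC[C@@H]1O[C@]1(C)C(=O)C=O | intermediate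
13 | (1S,3S,4S,6S)-3-hydroxy-1-methyl-4-(prop-1-en-2-yl)-7-oxabicyclo[4.1.0]heptan-2-one | C=C(C)[C@@H]1C[C@@H]2O[C@]2(C)C(=O)[C@H]1O | intermediate
14 | (2E)-2-methylbut-2-enoyl chloride (tigloyl chloride) | C/C=C(\C)C(Cl)=O | starting material
15 | (1S,3S,4S,6S)-1-methyl-2-oxo-4-(prop-1-en-2-yl)-7-oxabicyclo[4.1.0]heptan-3-yl (2E)-2-methylbut-2-enoate | C=C(C)[C@@H]1C[C@@H]2O[C@]2(C)C(=O)[C@H]1OC(=O)/C(C)=C/C | intermediate
16 | (1S,3S,4S,6S)-4-(3-hydroxyprop-1-en-2-yl)-1-methyl-2-oxo-7-oxabicyclo[4.1.0]heptan-3-yl (2E)-2-methylbut-2-enoate | C=C(CO)[C@@H]1C[C@@H]2O[C@]2(C)C(=O)[C@H]1OC(=O)/C(C)=C/C | intermediate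
17 | (1S,3S,4S,6S)-1-methyl-2-oxo-4-(3-oxoprop-1-en-2-yl)-7-oxabicyclo[4.1.0]heptan-3-yl (2E)-2-methylbut-2-enoate | C=C(C=O)[C@@H]1C[C@@H]2O[C@]2(C)C(=O)[C@H]1OC(=O)/C(C)=C/C | intermediate
18 | 4,4,5,5-tetramethyl-2-(2-methylbut-3-en-2-yl)-1,3,2-dioxaborolane | C=CC(C)(C)B1OC(C)(C)C(C)(C)O1 | starting material
19 | (1S,3S,4S,6S)-1-methyl-4-{6-methyl-3-[(4,4,5,5-tetramethyl-1,3,2-dioxaborolan-2-yl)oxy]hepta-1,5-dien-2-yl}-2-oxo-7-oxabicyclo[4.1.0]heptan-3-yl (2E)-2-methylbut-2-enoate (both C3′ epimers) | C=C(C(CC=C(C)C)OB1OC(C)(C)C(C)(C)O1)[C@@H]2C[C@@H]3O[C@]3(C)C(=O)[C@H]2OC(=O)/C(C)=C/C | intermediate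
20 | (1S,3S,4S,6S)-4-(3-hydroxy-6-methylhepta-1,5-dien-2-yl)-1-methyl-2-oxo-7-oxabicyclo[4.1.0]heptan-3-yl (2E)-2-methylbut-2-enoate (both C3′ epimers) | C=C(C(O)CC=C(C)C)[C@@H]1C[C@@H]2O[C@]2(C)C(=O)[C@H]1OC(=O)/C(C)=C/C | intermediate
21 | (1S,3S,4S,6S)-1-methyl-4-(6-methyl-3-oxohepta-1,5-dien-2-yl)-2-oxo-7-oxabicyclo[4.1.0]heptan-3-yl (2E)-2-methylbut-2-enoate | C=C(C(=O)CC=C(C)C)[C@@H]1C[C@@H]2O[C@]2(C)C(=O)[C@H]1OC(=O)/C(C)=C/C | intermediate
22 | (1S,3S,4S,6S)-4-[(4E)-6-hydroperoxy-6-methyl-3-oxohepta-1,4-dien-2-yl]-1-methyl-2-oxo-7-oxabicyclo[4.1.0]heptan-3-yl (2E)-2-methylbut-2-enoate | C=C(C(=O)/C=C/C(C)(C)OO)[C@@H]1C[C@@H]2O[C@]2(C)C(=O)[C@H]1OC(=O)/C(C)=C/C | target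

**Totals and risks**

Total step count: 11. Longest linear sequence: 11 steps (1 → 22); the route is fully linear.

Steps most likely to fail:

1. Step 6 (glyoxal-ene ring closure). The catalyst may discriminate the two aldehyde faces poorly against the pull of the resident oxirane (mismatched double stereodifferentiation), the α-ketol product may hold on to the metal and stall turnover, or the Lewis acid may open the oxirane. The fallback moves the ring closure to the alcohol oxidation level and puts it under substrate control. It sets out from carbinol 10: silylation (Et3SiOTf, 2,6-lutidine, CH2Cl2) should give the triethylsilyl ether of 10, F1. Alkylative hydrolysis of the dithiane (MeI, CaCO3, aqueous MeCN) should give 2-[(2S,3S)-2-methyl-3-(3-methylbut-2-en-1-yl)oxiran-2-yl]-2-(triethylsilyloxy)acetaldehyde, F2, whose epimers at the silyloxy carbon are separated and tried individually. A Me2AlCl-promoted type 1 carbonyl-ene cyclisation (CH2Cl2, −78 °C), in which the adjacent silyloxy stereocentre directs the aldehyde face, should give (1S,3S,4S,6S)-1-methyl-4-(prop-1-en-2-yl)-2-(triethylsilyloxy)-7-oxabicyclo[4.1.0]heptan-3-ol, F3. Acylation with 14 (pyridine, DMAP) should give the tiglate of F3, F4, and HF·pyridine should remove the silyl group to give the C2 alcohol corresponding to 15, F5. Dess–Martin oxidation of F5 comes back to the route at keto ester 15.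

2. Step 11 (photooxygenation). The perepoxide may abstract hydrogen from the cis-methyl group instead of the C4′ methylene (leakage to the secondary allylic hydroperoxide with an isopropenyl terminus), or the β,γ-enone may slip into conjugation before it is oxygenated. The fallback is a radical-chain autoxidation with ground-state oxygen, setting out from 21: O2 (1 atm) with a low-temperature initiator (di-tert-butyl hyponitrite or AIBN, benzene, 35–40 °C). Abstraction of the doubly activated C4′ hydrogen gives a delocalised radical that takes up oxygen at the tertiary terminus C6′, the known autoxidation mode of β,γ-unsaturated ketones to γ-hydroperoxy enones. This leads from 21 directly to 22 without a new intermediate.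

3. Step 8 (allylic oxidation). The selenium ene step may take the ring methine hydrogen at C4 instead of a methyl hydrogen (tertiary allylic alcohol), or conversion may stall at partial oxidation. The fallback goes through the allylic chloride, setting out from 15: ene-type chlorination with hypochlorous acid (Ca(OCl)2, solid CO2, CH2Cl2/H2O, 0 °C) should give (1S,3S,4S,6S)-4-(3-chloroprop-1-en-2-yl)-1-methyl-2-oxo-7-oxabicyclo[4.1.0]heptan-3-yl (2E)-2-methylbut-2-enoate, F6. Kornblum-type oxidation of F6 with N-methylmorpholine N-oxide (MeCN, rt) comes back to the route at enal 17.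

Further compounds
F1 | step 6 | triethylsilyl ether of carbinol 10 (both epimers at the silyloxy carbon) | CC(C)=CC[C@@H]1O[C@]1(C)C(O[Si](CC)(CC)CC)C1SCCCS1
F2 | step 6 | 2-[(2S,3S)-2-methyl-3-(3-methylbut-2-en-1-yl)oxiran-2-yl]-2-(triethylsilyloxy)acetaldehyde (epimers at the silyloxy carbon) | CC(C)=CC[C@@H]1O[C@]1(C)C(O[Si](CC)(CC)CC)C=O
F3 | step 6 | (1S,3S,4S,6S)-1-methyl-4-(prop-1-en-2-yl)-2-(triethylsilyloxy)-7-oxabicyclo[4.1.0]heptan-3-ol (C2 as carried from F2) | C=C(C)[C@@H]1C[C@@H]2O[C@]2(C)C(O[Si](CC)(CC)CC)[C@H]1O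
F4 | step 6 | (2E)-2-methylbut-2-enoate (tiglate) of F3 | C=C(C)[C@@H]1C[C@@H]2O[C@]2(C)C(O[Si](CC)(CC)CC)[C@H]1OC(=O)/C(C)=C/C
F5 | step 6 | C2 alcohol corresponding to keto ester 15 (2-hydroxy in place of 2-oxo) | C=C(C)[C@@H]1C[C@@H]2O[C@]2(C)C(O)[C@H]1OC(=O)/C(C)=C/C
F0 | step 11 | none | none
F6 | step 8 | (1S,3S,4S,6S)-4-(3-chloroprop-1-en-2-yl)-1-methyl-2-oxo-7-oxabicyclo[4.1.0]heptan-3-yl (2E)-2-methylbut-2-enoate | C=C(CCl)[C@@H]1C[C@@H]2O[C@]2(C)C(=O)[C@H]1OC(=O)/C(C)=C/C
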